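**Plan**
- Retrosynthesis: cut the interflavan bond C4(upper)–C6(lower) first (Friedel–Crafts alkylation by an upper C4 cation), then the aryl ether bond O1–C8a of each ring C, then the C3/C4 oxygens (alkene dihydroxylation) and the C2–C3 bond (aldehyde alkynylation).
- Forward, lower unit: 2-bromoisovanillin gives a bromo aryl alkyne; alkynylation of 4-(benzyloxy)benzaldehyde, Z-alkene, dihydroxylation and a C3/C4 cis-acetonide follow; copper-catalysed closure O1→C8a then forms ring C.
- Forward, upper unit: the same open-chain alcohol is oxidised and reduced back with inversion at C2, closed in the same way to the all-cis flavan, and converted to its 4β-benzylsulfanyl derivative; silver-mediated coupling, acetonide hydrolysis and hydrogenolysis finish the route.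
- Enabling feature: C8a of ring A lies between the C8 oxygen and C4a, so it can carry bromine from the starting aldehyde; the 3,4-cis diol of ring C can be held as a dioxolane, leaving O1 as the only oxygen able to reach C8a (six-membered closure); once O1 is on C8a, ring A is a 1,2,3-trioxygenated arene whose C6 (para to O1, ortho to O7) takes the upper C4 cation.
- Stereochemistry: lower C2 from the BINOL–Ti(OiPr)4 alkynylation; C3 and C4 of both units from osmylation of the Z-alkene anti to the C2 silyl ether; upper C2 from Felkin hydride addition; upper C4 from attack anti to the 2-aryl and 3-hydroxyl groups.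

Key step: step 10

Assumption: both units and their open-chain precursors are numbered as flavans (O1, C2, C3, C4, C4a, C5–C8, C8a); "upper" is the unit whose C4 carries the interflavan bond, "lower" is the flavan-3,4-diol unit. CIP descriptors were assigned by hand from the SMILES strings; where a name and a SMILES string differ, the SMILES string is the intended structure.

Step 1
Reactants: 1 2-bromo-3-hydroxy-4-methoxybenzaldehyde (2-bromoisovanillin)
Product: 2 2-bromo-3,4-dihydroxybenzaldehyde
Conditions: BBr3 (3 equiv), CH2Cl2, −78 °C to rt; then H2O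
Reagents that add atoms: none
Why: BBr3 cleaves the aryl methyl ether (Lewis acid-assisted SN2 demethylation) without touching the aldehyde or the C–Br bond, so that both phenols can later carry benzyl groups that leave in the last step.

Step 2
Reactants: 2 2-bromo-3,4-dihydroxybenzaldehyde
Product: 3 3,4-bis(benzyloxy)-2-bromobenzaldehyde
Conditions: BnBr (2.4 equiv), K2CO3, DMF, 60 °C
Reagents that add atoms: benzyl bromide (BrCc1ccccc1)
Why: Williamson etherification of both phenoxides gives base-stable benzyl ethers that survive every later step up to the final hydrogenolysis.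

Step 3
Reactants: 3 3,4-bis(benzyloxy)-2-bromobenzaldehyde
Product: 4 1,2-bis(benzyloxy)-3-bromo-4-ethynylbenzene
Conditions: dimethyl (1-diazo-2-oxopropyl)phosphonate, K2CO3, MeOH/THF, 0 °C to rt
Reagents that add atoms: dimethyl (1-diazo-2-oxopropyl)phosphonate (COP(=O)(OC)C(=[N+]=[N-])C(C)=O)
Why: Ohira–Bestmann (Seyferth–Gilbert) homologation converts the non-enolisable aryl aldehyde into the terminal alkyne under mild base that leaves the aryl bromide and benzyl ethers intact.

Step 4
Reactants: 4 1,2-bis(benzyloxy)-3-bromo-4-ethynylbenzene; 5 4-(benzyloxy)benzaldehyde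
Product: 7 (S)-1-[4-(benzyloxy)phenyl]-3-[3,4-bis(benzyloxy)-2-bromophenyl]prop-2-yn-1-ol, via alkynyl(ethyl)zinc reagent 6 (not isolated)
Conditions: 4 (2 equiv, excess recovered), Et2Zn (2 equiv), toluene, 110 °C; then (R)-1,1'-bi-2-naphthol (20 mol %), Ti(OiPr)4 (50 mol %), 5 (1 equiv), CH2Cl2/toluene, rt; sat. aq NH4Cl
Reagents that add atoms: diethylzinc (CC[Zn]CC; its ethylzinc unit is carried only by intermediate 6)
Why: Catalytic asymmetric addition of an alkynylzinc to an aromatic aldehyde under BINOL–Ti(OiPr)4 control sets C2 of the lower unit, the (R)-ligand being the antipode expected to give the (S)-carbinol by analogy with simple aryl aldehyde/arylacetylene pairs.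

Step 5
Reactants: 7 (S)-1-[4-(benzyloxy)phenyl]-3-[3,4-bis(benzyloxy)-2-bromophenyl]prop-2-yn-1-ol
Product: 8 tert-butyldimethylsilyl ether of 7
Conditions: TBSCl, imidazole, DMF, rt
Reagents that add atoms: tert-butyldimethylsilyl chloride (CC(C)(C)[Si](C)(C)Cl)
Why: Silylation blocks O1 so that the later acetonide can only span O3/O4, and provides the allylic ether that directs step 7.

Step 6
Reactants: 8 silyl ether of the propargylic alcohol
Product: 9 (1R,2Z)-allylic silyl ether
Conditions: H2 (1 atm), Pd/CaCO3 poisoned with Pb(OAc)2 (Lindlar catalyst), quinoline, EtOAc, rt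
Reagents that add atoms: none
Why: Lindlar semihydrogenation adds hydrogen syn to the alkyne and should stop at the Z-alkene, the poisoned catalyst sparing the aryl bromide and the benzyl ethers (the CIP label at C2 changes from S to R only because the priorities change).

Step 7
Reactants: 9 (1R,2Z)-allylic silyl ether
Product: 10 (1R,2R,3S)-3-[4-(benzyloxy)phenyl]-1-[3,4-bis(benzyloxy)-2-bromophenyl]-3-[(tert-butyldimethylsilyl)oxy]propane-1,2-diol
Conditions: OsO4 (5 mol %), N-methylmorpholine N-oxide (1.5 equiv), acetone/H2O, 0 °C to rt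
Reagents that add atoms: OsO4 (O=[Os](=O)(=O)=O; delivers both oxygen atoms, catalytic); N-methylmorpholine N-oxide (C[N+]1([O-])CCOCC1; terminal oxidant); water (O)
Why: Catalytic osmylation adds syn to the Z-alkene (C3/C4 erythro) and, in the conformer with the carbinol C–H in the alkene plane (least allylic 1,3-strain), from the face anti to the allylic silyloxy group (C2/C3 anti), which is the known substrate-controlled outcome for Z-allylic ethers and should give the all-erythro pattern of the lower unit.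

Step 8
Reactants: 10 silyl ether diol
Product: 11 silyl ether cis-acetonide
Conditions: 2-methoxypropene (3 equiv), PPTS (5 mol %), CH2Cl2, 0 °C; Et3N quench
Reagents that add atoms: 2-methoxypropene (COC(C)=C)
Why: Kinetic acetalisation under weak acid ties O3 and O4 into a cis-dioxolane (the temporary ring) without ionising the benzylic C4–O bond.

Step 9
Reactants: 11 silyl ether cis-acetonide
Product: 12 (S)-[4-(benzyloxy)phenyl][(4S,5R)-5-[3,4-bis(benzyloxy)-2-bromophenyl]-2,2-dimethyl-1,3-dioxolan-4-yl]methanol (anti alcohol)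
Conditions: TBAF (1.2 equiv), THF, 0 °C to rt
Reagents that add atoms: none
Why: Fluoride cleaves the Si–O bond selectively and frees O1 as the only hydroxyl group of the molecule.

Step 10
Reactants: 12 anti alcohol
Product: 13 (2S,3S,4R)-7,8-bis(benzyloxy)-2-[4-(benzyloxy)phenyl]-3,4-(isopropylidenedioxy)chromane (lower flavan acetonide, 2,3-trans-3,4-cis)
Conditions: CuI (10 mol %), 3,4,7,8-tetramethyl-1,10-phenanthroline (20 mol %), Cs2CO3 (2 equiv), toluene, 110 °C, argon
Reagents that add atoms: none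
Why: The caesium alkoxide of O1 binds the phenanthroline-ligated monovalent copper centre, the C8a–Br bond adds oxidatively, and C–O reductive elimination from trivalent copper forms O1–C8a and returns the catalyst. The closest known reaction type is the Ullmann-type copper-catalysed intramolecular O-arylation of secondary alcohols by ortho-haloarenes that gives chromans. The one ring closed is the six-membered pyran ring C, by ipso attack of the tethered alkoxide at C8a (6-exo mode, through a seven-membered aryl copper alkoxide). No stereocentre is formed: only the O–H and C8a–Br bonds are broken, so C2, C3 and C4 are carried over unchanged and the 2,3-trans-3,4-cis pattern follows from the anti,anti triol. The selectivity needed is for O1 over O3 and O4 and against oxidation of the benzylic carbinol: the cis-dioxolane ties up O3 and O4 and holds the bromoarene and the carbinol on the same face of the five-membered ring, and copper is used because its alkoxides do not readily undergo β-hydride elimination. The closure also turns ring A into a 1,2,3-trioxygenated arene, which makes C6 the nucleophilic site used in step 15.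

Step 11
Reactants: 12 anti alcohol
Product: 14 [4-(benzyloxy)phenyl][(4R,5R)-5-[3,4-bis(benzyloxy)-2-bromophenyl]-2,2-dimethyl-1,3-dioxolan-4-yl]methanone
Conditions: Dess–Martin periodinane (1.3 equiv), NaHCO3, CH2Cl2, 0 °C to rt
Reagents that add atoms: none
Why: Buffered Dess–Martin oxidation gives the aryl ketone under near-neutral conditions, so the epimerisable α-carbon of the cis-dioxolane (C3) should be preserved.

Step 12
Reactants: 14 dioxolanyl aryl ketone
Product: 15 (R)-[4-(benzyloxy)phenyl][(4S,5R)-5-[3,4-bis(benzyloxy)-2-bromophenyl]-2,2-dimethyl-1,3-dioxolan-4-yl]methanol (syn alcohol)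
Conditions: LiBH(s-Bu)3 (1.5 equiv), THF, −78 °C; then H2O
Reagents that add atoms: none
Why: The bulky, non-chelating hydride adds to the ketone anti to the C3–O bond of the dioxolane (Felkin–Anh addition to an α-alkoxy ketone), which should give the 2,3-syn carbinol with C2 inverted relative to 12; any 12 formed alongside is separated and returned to step 10.

Step 13
Reactants: 15 syn alcohol
Product: 16 (2R,3S,4R)-7,8-bis(benzyloxy)-2-[4-(benzyloxy)phenyl]-3,4-(isopropylidenedioxy)chromane (upper flavan acetonide, 2,3-cis-3,4-cis)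
Conditions: CuI (10 mol %), 3,4,7,8-tetramethyl-1,10-phenanthroline (20 mol %), Cs2CO3 (2 equiv), toluene, 110 °C, argon
Reagents that add atoms: none
Why: The same Ullmann-type intramolecular O-arylation as in step 10 closes ring C of the upper unit with retention at C2, C3 and C4, giving the all-cis flavan.

Step 14
Reactants: 16 upper flavan acetonide
Product: 17 (2R,3S,4S)-4-(benzylsulfanyl)-7,8-bis(benzyloxy)-2-[4-(benzyloxy)phenyl]chroman-3-ol (2,3-cis-3,4-trans)
Conditions: PhCH2SH (5 equiv), BF3·OEt2 (0.3 equiv), CH2Cl2, −40 to −10 °C; aq NaHCO3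
Reagents that add atoms: phenylmethanethiol (SCc1ccccc1)
Why: Acid-mediated thiolysis of the C4 oxygen of a flavan-3,4-diol derivative (ionisation of the benzylic C4–O bond, capture by the thiol anti to the 2-aryl and 3-oxygen groups, loss of acetone) turns the acetonide into a leaving group that only a thiophilic activator will remove; either C4 epimer would serve in step 15.

Step 15
Reactants: 17 4β-benzylsulfanyl flavan-3-ol; 13 lower flavan acetonide
Product: 18 dimer acetonide
Conditions: AgBF4 (2.5 equiv), 2,6-di-tert-butyl-4-methylpyridine (3 equiv), 13 (3 equiv, excess recovered), 4 Å molecular sieves, THF, −20 to 0 °C, slow addition of 17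
Reagents that add atoms: none
Why: Silver abstracts the benzylsulfanyl group to give the C4 benzylic cation (stabilised by O1 and the para C7 oxygen), which alkylates C6 of 13 in a Friedel–Crafts reaction of the kind used for proanthocyanidin interflavan bonds, the arene approaching anti to the 2-aryl and 3-hydroxyl groups (4β, 3,4-trans) while the hindered pyridine takes up the proton so that the acetonide of 13 is not ionised.

Step 16
Reactants: 18 dimer acetonide
Product: 19 hexa-O-benzyl derivative of the target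
Conditions: AcOH/H2O/THF (3:1:1), 40 °C
Reagents that add atoms: none
Why: Mild aqueous acid hydrolyses the isopropylidene ketal through its tertiary oxocarbenium ion, which should form much more readily than the benzylic C4 cation, so the 3,4-cis diol is released with C4 unchanged.

Step 17
Reactants: 19 hexa-O-benzyl derivative of the target
Product: 20 target
Conditions: H2 (1 atm), Pd(OH)2/C, EtOAc/MeOH (1:1), rt; filtration under argon
Reagents that add atoms: none
Why: Hydrogenolysis of the six aryl benzyl ethers under neutral conditions should be much faster than cleavage of the free secondary benzylic C4–OH or of the interflavan bond, and no stereocentre is touched.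

**Compound list**
1 | 2-bromo-3-hydroxy-4-methoxybenzaldehyde (2-bromoisovanillin) | O=Cc1ccc(OC)c(O)c1Br | starting material
2 | 2-bromo-3,4-dihydroxybenzaldehyde | O=Cc1ccc(O)c(O)c1Br | intermediate
3 | 3,4-bis(benzyloxy)-2-bromobenzaldehyde | O=Cc1ccc(OCc2ccccc2)c(OCc2ccccc2)c1Br | intermediate
4 | 1,2-bis(benzyloxy)-3-bromo-4-ethynylbenzene | C#Cc1ccc(OCc2ccccc2)c(OCc2ccccc2)c1Br | intermediate
5 | 4-(benzyloxy)benzaldehyde | O=Cc1ccc(OCc2ccccc2)cc1 | starting material
6 | {[3,4-bis(benzyloxy)-2-bromophenyl]ethynyl}(ethyl)zinc | CC[Zn]C#Cc1ccc(OCc2ccccc2)c(OCc2ccccc2)c1Br | intermediate (not isolated)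
7 | (S)-1-[4-(benzyloxy)phenyl]-3-[3,4-bis(benzyloxy)-2-bromophenyl]prop-2-yn-1-ol | C(c1ccccc1)Oc1ccc(cc1)[C@H](O)C#Cc1ccc(OCc2ccccc2)c(OCc2ccccc2)c1Br | intermediate
8 | tert-butyl({(1S)-1-[4-(benzyloxy)phenyl]-3-[3,4-bis(benzyloxy)-2-bromophenyl]prop-2-yn-1-yl}oxy)dimethylsilane | C(c1ccccc1)Oc1ccc(cc1)[C@H](O[Si](C)(C)C(C)(C)C)C#Cc1ccc(OCc2ccccc2)c(OCc2ccccc2)c1Br | intermediate
9 | tert-butyl({(1R,2Z)-1-[4-(benzyloxy)phenyl]-3-[3,4-bis(benzyloxy)-2-bromophenyl]prop-2-en-1-yl}oxy)dimethylsilane | C(c1ccccc1)Oc1ccc(cc1)[C@H](O[Si](C)(C)C(C)(C)C)/C=C\c1ccc(OCc2ccccc2)c(OCc2ccccc2)c1Br | intermediate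
10 | (1R,2R,3S)-3-[4-(benzyloxy)phenyl]-1-[3,4-bis(benzyloxy)-2-bromophenyl]-3-[(tert-butyldimethylsilyl)oxy]propane-1,2-diol | C(c1ccccc1)Oc1ccc(cc1)[C@H](O[Si](C)(C)C(C)(C)C)[C@H](O)[C@H](O)c1ccc(OCc2ccccc2)c(OCc2ccccc2)c1Br | intermediate
11 | tert-butyl{(S)-[4-(benzyloxy)phenyl][(4R,5R)-5-[3,4-bis(benzyloxy)-2-bromophenyl]-2,2-dimethyl-1,3-dioxolan-4-yl]methoxy}dimethylsilane (cis-dioxolane) | C(c1ccccc1)Oc1ccc(cc1)[C@H](O[Si](C)(C)C(C)(C)C)[C@@H]1OC(C)(C)O[C@@H]1c1ccc(OCc2ccccc2)c(OCc2ccccc2)c1Br | intermediate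
12 | (S)-[4-(benzyloxy)phenyl][(4S,5R)-5-[3,4-bis(benzyloxy)-2-bromophenyl]-2,2-dimethyl-1,3-dioxolan-4-yl]methanol (cis-dioxolane, anti alcohol) | C(c1ccccc1)Oc1ccc(cc1)[C@H](O)[C@@H]1OC(C)(C)O[C@@H]1c1ccc(OCc2ccccc2)c(OCc2ccccc2)c1Br | intermediate
13 | (2S,3S,4R)-7,8-bis(benzyloxy)-2-[4-(benzyloxy)phenyl]-3,4-(isopropylidenedioxy)chromane (flavan numbering; 2,3-trans-3,4-cis; tri-O-benzyl-ent-oritin-4α-ol acetonide) | C(c1ccccc1)Oc1ccc2c(c1OCc1ccccc1)O[C@@H](c1ccc(OCc3ccccc3)cc1)[C@@H]1OC(C)(C)O[C@@H]12 | intermediate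
14 | [4-(benzyloxy)phenyl][(4R,5R)-5-[3,4-bis(benzyloxy)-2-bromophenyl]-2,2-dimethyl-1,3-dioxolan-4-yl]methanone (cis-dioxolane) | C(c1ccccc1)Oc1ccc(cc1)C(=O)[C@@H]1OC(C)(C)O[C@@H]1c1ccc(OCc2ccccc2)c(OCc2ccccc2)c1Br | intermediate
15 | (R)-[4-(benzyloxy)phenyl][(4S,5R)-5-[3,4-bis(benzyloxy)-2-bromophenyl]-2,2-dimethyl-1,3-dioxolan-4-yl]methanol (cis-dioxolane, syn alcohol) | C(c1ccccc1)Oc1ccc(cc1)[C@@H](O)[C@@H]1OC(C)(C)O[C@@H]1c1ccc(OCc2ccccc2)c(OCc2ccccc2)c1Br | intermediate
16 | (2R,3S,4R)-7,8-bis(benzyloxy)-2-[4-(benzyloxy)phenyl]-3,4-(isopropylidenedioxy)chromane (flavan numbering; 2,3-cis-3,4-cis; tri-O-benzylteracacidin acetonide) | C(c1ccccc1)Oc1ccc2c(c1OCc1ccccc1)O[C@H](c1ccc(OCc3ccccc3)cc1)[C@@H]1OC(C)(C)O[C@@H]12 | intermediate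
17 | (2R,3S,4S)-4-(benzylsulfanyl)-7,8-bis(benzyloxy)-2-[4-(benzyloxy)phenyl]-3,4-dihydro-2H-chromen-3-ol (2,3-cis-3,4-trans) | C(c1ccccc1)Oc1ccc(cc1)[C@H]1Oc2c(ccc(OCc3ccccc3)c2OCc2ccccc2)[C@H](SCc2ccccc2)[C@H]1O | intermediate
18 | hexa-O-benzyl-3,4-O-isopropylidene derivative of the target (upper unit 2,3-cis-3,4-trans with free 3-OH; lower unit 2,3-trans-3,4-cis acetonide) | C(c1ccccc1)Oc1ccc(cc1)[C@H]1Oc2c(ccc(OCc3ccccc3)c2OCc2ccccc2)[C@H](c2cc3c(c(OCc4ccccc4)c2OCc2ccccc2)O[C@@H](c2ccc(OCc4ccccc4)cc2)[C@@H]2OC(C)(C)O[C@H]32)[C@H]1O | intermediate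
19 | hexa-O-benzyl derivative of the target (7,8,4'-tri-O-benzyl on each unit; free 3-OH on the upper and 3,4-diol on the lower unit) | C(c1ccccc1)Oc1ccc(cc1)[C@H]1Oc2c(ccc(OCc3ccccc3)c2OCc2ccccc2)[C@H](c2cc3c(c(OCc4ccccc4)c2OCc2ccccc2)O[C@@H](c2ccc(OCc4ccccc4)cc2)[C@H](O)[C@@H]3O)[C@H]1O | intermediate
20 | (2R,3R,4S)-2-(4-hydroxyphenyl)-4-[(2S,3R,4R)-3,4,7,8-tetrahydroxy-2-(4-hydroxyphenyl)-3,4-dihydro-2H-chromen-6-yl]-3,4-dihydro-2H-chromene-3,7,8-triol | Oc1ccc([C@H]2Oc3c(ccc(O)c3O)[C@H](c3cc4c(c(O)c3O)O[C@@H](c3ccc(O)cc3)[C@H](O)[C@@H]4O)[C@H]2O)cc1 | target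

**Step count and risks**
Total step count: 17. Longest linear sequence: 16 steps (1 → 12 → 14 → 17 → 20, i.e. steps 1–9 and 11–17); the lower-unit branch is 13 steps (steps 1–10 and 15–17).

Steps most likely to fail:

1. Step 15 (interflavan coupling). The 1,2,3-trioxygenated ring A of 13 is only moderately nucleophilic. The C4 cation may therefore be captured by the free 3-hydroxyl group or by C6 of a second molecule of 17 (self-condensation), or attack C5 instead of C6. The fallback blocks the competing carbon site; it sets out from 16 and returns at 20. Bromination of 16 with N-bromosuccinimide (CH2Cl2, −20 °C) at C6 of ring A (para to O1) should give the 6-bromo upper flavan acetonide F1. Thiolysis as in step 14 gives the 6-bromo 4β-benzylsulfanyl flavan-3-ol F2. Coupling with 13 as in step 15 gives the bromo dimer acetonide F3. Hydrolysis as in step 16 gives the bromo dimer F4. Hydrogenolysis over Pd(OH)2/C with Et3N then removes the six benzyl groups and the aryl bromide to give 20.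

2. Step 7 (dihydroxylation). The aryl group on the carbinol carbon may compete with the silyloxy group for control of the osmylation face, giving poor facial selectivity and the C3/C4-epimeric diol. The fallback replaces substrate control by reagent control; it sets out from 3 and returns at 14. Claisen–Schmidt condensation of 3 with 4'-(benzyloxy)acetophenone (KOH, EtOH) gives the (E)-chalcone F5. Juliá–Colonna epoxidation (poly-L-leucine, urea–H2O2, DBU, THF) gives the (2R,3S)-epoxy ketone F6. BF3·OEt2 in acetone at low temperature converts the epoxide into the cis-dioxolane with inversion at the benzylic carbon, giving 14. Chelation-controlled reduction of 14 with Zn(BH4)2 then supplies the anti alcohol 12 for step 10, while step 12 runs as before.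

3. Step 16 (acetonide hydrolysis). Acid may ionise the benzylic C4–O bond of the lower unit instead of the ketal carbon, causing epimerisation or solvolysis at C4, or may cleave the interflavan bond. The fallback avoids acid on the lower unit altogether; it sets out from 7 and returns at 19. Lindlar semihydrogenation of 7 gives the (Z)-allylic alcohol F7. The copper-catalysed O-arylation of step 10 (90 °C) closes it to the 2H-chromene F8. OsO4/N-methylmorpholine N-oxide adds anti to the 2-aryl group to give the 2,3-trans-3,4-cis flavan-3,4-diol F9. Ac2O/pyridine gives the diacetate F10, which silver does not ionise. Coupling with 17 as in step 15 gives the dimer diacetate F11, and K2CO3/MeOH removes the acetates to give 19.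

Further compounds
F1 | step 15 | (2R,3S,4R)-7,8-bis(benzyloxy)-2-[4-(benzyloxy)phenyl]-6-bromo-3,4-(isopropylidenedioxy)chromane | C(c1ccccc1)Oc1c(Br)cc2c(c1OCc1ccccc1)O[C@H](c1ccc(OCc3ccccc3)cc1)[C@@H]1OC(C)(C)O[C@@H]12
F2 | step 15 | (2R,3S,4S)-4-(benzylsulfanyl)-7,8-bis(benzyloxy)-2-[4-(benzyloxy)phenyl]-6-bromo-3,4-dihydro-2H-chromen-3-ol | C(c1ccccc1)Oc1ccc(cc1)[C@H]1Oc2c(cc(Br)c(OCc3ccccc3)c2OCc2ccccc2)[C@H](SCc2ccccc2)[C@H]1O
F3 | step 15 | 6-bromo (upper unit) derivative of dimer acetonide 18 | C(c1ccccc1)Oc1ccc(cc1)[C@H]1Oc2c(cc(Br)c(OCc3ccccc3)c2OCc2ccccc2)[C@H](c2cc3c(c(OCc4ccccc4)c2OCc2ccccc2)O[C@@H](c2ccc(OCc4ccccc4)cc2)[C@@H]2OC(C)(C)O[C@H]32)[C@H]1O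
F4 | step 15 | 6-bromo (upper unit) derivative of hexa-O-benzyl dimer 19 | C(c1ccccc1)Oc1ccc(cc1)[C@H]1Oc2c(cc(Br)c(OCc3ccccc3)c2OCc2ccccc2)[C@H](c2cc3c(c(OCc4ccccc4)c2OCc2ccccc2)O[C@@H](c2ccc(OCc4ccccc4)cc2)[C@H](O)[C@@H]3O)[C@H]1O
F5 | step 7 | (E)-1-[4-(benzyloxy)phenyl]-3-[3,4-bis(benzyloxy)-2-bromophenyl]prop-2-en-1-one | O=C(/C=C/c1ccc(OCc2ccccc2)c(OCc2ccccc2)c1Br)c1ccc(OCc2ccccc2)cc1
F6 | step 7 | [4-(benzyloxy)phenyl][(2R,3S)-3-[3,4-bis(benzyloxy)-2-bromophenyl]oxiran-2-yl]methanone | C(c1ccccc1)Oc1ccc(cc1)C(=O)[C@@H]1O[C@H]1c1ccc(OCc2ccccc2)c(OCc2ccccc2)c1Br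
F7 | step 16 | (1R,2Z)-1-[4-(benzyloxy)phenyl]-3-[3,4-bis(benzyloxy)-2-bromophenyl]prop-2-en-1-ol | C(c1ccccc1)Oc1ccc(cc1)[C@H](O)/C=C\c1ccc(OCc2ccccc2)c(OCc2ccccc2)c1Br
F8 | step 16 | (R)-7,8-bis(benzyloxy)-2-[4-(benzyloxy)phenyl]-2H-chromene | C(c1ccccc1)Oc1ccc2C=C[C@H](c3ccc(OCc4ccccc4)cc3)Oc2c1OCc1ccccc1
F9 | step 16 | (2S,3R,4R)-7,8-bis(benzyloxy)-2-[4-(benzyloxy)phenyl]chromane-3,4-diol | C(c1ccccc1)Oc1ccc2c(c1OCc1ccccc1)O[C@@H](c1ccc(OCc3ccccc3)cc1)[C@H](O)[C@@H]2O
F10 | step 16 | (2S,3S,4R)-7,8-bis(benzyloxy)-2-[4-(benzyloxy)phenyl]chromane-3,4-diyl diacetate | C(c1ccccc1)Oc1ccc2c(c1OCc1ccccc1)O[C@@H](c1ccc(OCc3ccccc3)cc1)[C@H](OC(C)=O)[C@@H]2OC(C)=O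
F11 | step 16 | 3,4-di-O-acetyl (lower unit) derivative of hexa-O-benzyl dimer 19 | C(c1ccccc1)Oc1ccc(cc1)[C@H]1Oc2c(ccc(OCc3ccccc3)c2OCc2ccccc2)[C@H](c2cc3c(c(OCc4ccccc4)c2OCc2ccccc2)O[C@@H](c2ccc(OCc4ccccc4)cc2)[C@H](OC(C)=O)[C@@H]3OC(C)=O)[C@H]1O
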